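## Retrosynthetic overview

1. Labels: ring A is the chlorinated benzoyl ring (C1A acyl, C2A OH, C3A Cl, C4A OMe, C5A H, C6A propyl) and ring B is the benzoic acid ring (C1B CO2H, C2B OH, C3B H, C4B O-aroyl, C5B H, C6B propyl). The plan rests on ring B being a resorcinol whose free C2B hydroxyl is meta to the acylated C4B oxygen, the pattern obtained when a ketene carbonyl (becoming C2B–OH) is annulated with an oxygen-bearing alkyne (becoming C4B–O).
2. Target ⇐ BCl3 removal of the benzyl ester and of the chelated C2A methyl ether ⇐ protodesilylation at C3B.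
3. Ring B, the only ring built ⇐ benzannulation of the vinylketene from an E-alkenyl diazoketone (C5B–C6B by Wolff shift) with the silyl ynol ester of the ring A acid (C2B–C3B and C4B–C5B, then C1B–C2B). The depside C4B–O–C(=O) link arrives on the alkyne, so no phenol has to attack the doubly ortho-substituted ring A carbonyl.
4. Ynol ester ⇐ ring A carboxylate + silylethynyl(phenyl)iodonium triflate. Ring A acid ⇐ 5-propylresorcinol (ring A is bought) by methylation, lithiation–chlorination at C3A, formylation and oxidation.
5. Diazoketone ⇐ detrifluoroacetylative diazo transfer on the methyl ketone ⇐ Wittig reaction of an α-propyl acetyl ylide with benzyl glyoxylate.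

Key step: step 11

Assumption: the diazoketone is used as its E isomer (ester trans to the diazoacetyl group). C1B ends as an aromatic carbon, so this geometry does not reach the product and is chosen only for the course of the pericyclic cascade.

## Route

Step 1
Reactants: 1 5-propylbenzene-1,3-diol (divarinol)
Product: 2 1,3-dimethoxy-5-propylbenzene
Conditions: MeI, K2CO3, acetone, reflux
Reagents that add atoms: iodomethane, CI
Why: Williamson ether synthesis, in which both phenoxides are methylated by SN2 attack on MeI and nothing else in 1 is nucleophilic.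

Step 2
Reactants: 2 1,3-dimethoxy-5-propylbenzene
Product: 4 2-chloro-1,3-dimethoxy-5-propylbenzene, via aryllithium 3 (not isolated)
Conditions: n-BuLi, THF, 0 °C → rt; then C2Cl6, −78 °C → rt
Reagents that add atoms: hexachloroethane, ClC(Cl)(Cl)C(Cl)(Cl)Cl
Why: Directed ortho-metalation, where the position between the two methoxy groups is by far the most acidic, so lithiation and chlorine transfer from C2Cl6 fix the halogen at the future C3A, a site that electrophilic chlorination of such rings does not reach cleanly.

Step 3
Reactants: 4 2-chloro-1,3-dimethoxy-5-propylbenzene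
Product: 5 3-chloro-2,4-dimethoxy-6-propylbenzaldehyde
Conditions: Cl2CHOMe, TiCl4, CH2Cl2, −10 → 0 °C; then aq HCl
Reagents that add atoms: dichloromethyl methyl ether, COC(Cl)Cl; water, O
Why: Rieche formylation (Friedel–Crafts type), in which the two free ring positions of 4 are equivalent by symmetry and each is ortho to one methoxy group and para to the other, so only one aldehyde can form.

Step 4
Reactants: 5 3-chloro-2,4-dimethoxy-6-propylbenzaldehyde
Product: 6 3-chloro-2,4-dimethoxy-6-propylbenzoic acid
Conditions: NaClO2, NaH2PO4, 2-methylbut-2-ene, t-BuOH–H2O, rt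
Reagents that add atoms: sodium chlorite, [Na+].[O-]Cl=O
Why: Pinnick oxidation, which converts even hindered aromatic aldehydes to acids, while 2-methylbut-2-ene traps the hypochlorous acid that would otherwise chlorinate C5A.

Step 5
Reactants: 6 3-chloro-2,4-dimethoxy-6-propylbenzoic acid; 7 phenyl[(trimethylsilyl)ethynyl]iodonium trifluoromethanesulfonate
Product: 10 2-(trimethylsilyl)ethynyl 3-chloro-2,4-dimethoxy-6-propylbenzoate, via sodium carboxylate 8 (not isolated), via alkylidene carbene 9 (not isolated)
Conditions: NaH, THF, 0 °C; then 7, CH2Cl2, 0 °C → rt, dry work-up, short plug of deactivated silica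
Reagents that add atoms: none
Why: Known alkynyl carboxylate synthesis from alkynyl(aryl)iodonium salts, in which the carboxylate oxygen of 8 adds to the silyl-bearing β-carbon of 7, iodobenzene departs and the 1,2-silyl shift in carbene 9 sets the C(sp)–O bond, all at the unhindered oxygen so that the two ortho substituents of ring A do not matter.

Step 6
Reactants: 11 dibenzyl (2R,3R)-tartrate (dibenzyl L-tartrate)
Product: 12 benzyl glyoxylate (benzyl 2-oxoacetate)
Conditions: H5IO6, Et2O, rt; filter, use fresh
Reagents that add atoms: none
Why: Malaprade glycol cleavage, in which periodic acid splits the vicinal diol into two molecules of the same aldehyde and the two stereocentres of 11 are lost without consequence.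

Step 7
Reactants: 13 butyltriphenylphosphonium bromide
Product: 15 3-(triphenyl-λ5-phosphanylidene)hexan-2-one, via butylidene ylide 14 (not isolated)
Conditions: 13 (2 equiv), n-BuLi (2 equiv), THF, 0 °C; then AcCl (1 equiv), −78 °C → rt; filter off the phosphonium salt
Reagents that add atoms: acetyl chloride, CC(=O)Cl
Why: C-acylation of a non-stabilised ylide with transylidation, where one equivalent of 14 is acetylated at carbon and the second deprotonates the resulting acylphosphonium salt to give the stabilised ylide.

Step 8
Reactants: 12 benzyl glyoxylate; 15 3-(triphenyl-λ5-phosphanylidene)hexan-2-one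
Product: 16 benzyl (2E)-4-oxo-3-propylpent-2-enoate
Conditions: toluene, 60 °C
Reagents that add atoms: none
Why: Wittig olefination with a stabilised α-substituted ylide, which places the acyl group trans to the aldehyde substituent (here the ester) and so should give the E alkene, the very electrophilic glyoxylate making up for the low reactivity of the ylide.

Step 9
Reactants: 16 benzyl (2E)-4-oxo-3-propylpent-2-enoate
Product: 18 benzyl (2E)-7,7,7-trifluoro-4,6-dioxo-3-propylhept-2-enoate, via lithium enolate 17 (not isolated)
Conditions: 16 added slowly to LiN(SiMe3)2, THF, −78 °C; then CF3CO2CH2CF3; dilute aq HCl; crude product taken on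
Reagents that add atoms: 2,2,2-trifluoroethyl trifluoroacetate, O=C(OCC(F)(F)F)C(F)(F)F
Why: Claisen-type trifluoroacetylation of the kinetic methyl enolate, formed by carbonyl-directed deprotonation with the hindered amide base under inverse addition and captured at once by the highly reactive trifluoroacetate.

Step 10
Reactants: 18 benzyl (2E)-7,7,7-trifluoro-4,6-dioxo-3-propylhept-2-enoate
Product: 19 benzyl (2E)-5-diazo-4-oxo-3-propylpent-2-enoate
Conditions: MsN3, Et3N, H2O (1 equiv), MeCN, rt
Reagents that add atoms: methanesulfonyl azide, CS(=O)(=O)N=[N+]=[N-]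
Why: Regitz-type detrifluoroacetylative diazo transfer, the standard entry to α,β-unsaturated diazoketones, which avoids the acid chloride–diazomethane route, where diazomethane would add as a 1,3-dipole to the electron-poor alkene.

Step 11
Reactants: 10 2-(trimethylsilyl)ethynyl 3-chloro-2,4-dimethoxy-6-propylbenzoate; 19 benzyl (2E)-5-diazo-4-oxo-3-propylpent-2-enoate
Product: 24 benzyl 4-[(3-chloro-2,4-dimethoxy-6-propylbenzoyl)oxy]-2-hydroxy-6-propyl-3-(trimethylsilyl)benzoate, via vinylketene 20 (not isolated), via cyclobutenone 21 (not isolated), via dienylketene 22 (not isolated), via cyclohexadienone 23 (not isolated)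
Conditions: 19 (1.5 equiv, in portions), degassed CH2Cl2, hν (medium-pressure Hg lamp, Pyrex filter, λ > 300 nm), rt; then solvent switch to toluene, 90 °C
Reagents that add atoms: none
Why: Proposed new method: light expels N2 from 19 and the alkenyl group migrates to the diazo carbon (Wolff rearrangement, C5B–C6B) to give the ester-activated vinylketene 20, which should add to ynol ester 10 in a (2+2) cycloaddition (C2B–C3B and C4B–C5B) to give cyclobutenone 21. Heating opens 21 by reversible four-electron electrocyclic cleavage of C2B–C5B to the silyl dienylketene 22, ring B then closes as a six-membered carbocycle by six-electron electrocyclisation (C1B–C2B), and dienone 23 enolises to the C2B phenol 24. The closest known reaction type is the Danheiser benzannulation of diazoketone-derived vinylketenes with alkoxyalkynes, siloxyalkynes and N-acyl or N-sulfonyl ynamides; alkynyl carboxylates have not been used, and they are expected to react because they are the oxygen analogues of the N-acyl ynamides and because 20 is an unusually electrophilic ketene. The selectivity required is the orientation of the (2+2) step: the lone pair of the ester oxygen and the β-silicon effect both make the silyl-bearing carbon the nucleophilic end, so it bonds to the ketene carbonyl carbon and the aroyloxy group ends up meta to the new phenol. The E geometry of 19 holds the benzyl ester away from the ketene carbon, which prevents oxa-electrocyclisation onto the ester carbonyl and puts hydrogen rather than the ester on the inside of the ring-closing transition state, while Pyrex-filtered light spares the aryl ester chromophores from photo-Fries cleavage. No lasting stereocentre is made, since C5B in 21 and C1B in 23 are transient racemic sp3 centres that become aromatic carbons.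

Step 12
Reactants: 24 benzyl 4-[(3-chloro-2,4-dimethoxy-6-propylbenzoyl)oxy]-2-hydroxy-6-propyl-3-(trimethylsilyl)benzoate
Product: 25 benzyl 4-[(3-chloro-2,4-dimethoxy-6-propylbenzoyl)oxy]-2-hydroxy-6-propylbenzoate
Conditions: CF3CO2H, CH2Cl2, 0 °C → rt; evaporate
Reagents that add atoms: none
Why: Ipso-protodesilylation (electrophilic aromatic substitution), fast at C3B because this carbon is ortho to the free phenol and strain is released, and placed before the BCl3 step because BCl3 would attack the aryl–silicon bond.

Step 13
Reactants: 25 benzyl 4-[(3-chloro-2,4-dimethoxy-6-propylbenzoyl)oxy]-2-hydroxy-6-propylbenzoate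
Product: 26 3-chlorodivaricatic acid
Conditions: BCl3 (excess), C6HMe5, CH2Cl2, −78 → 0 °C; then aq HCl
Reagents that add atoms: none
Why: Chelation-directed Lewis acid dealkylation, in which BCl3 held between the depside carbonyl and the crowded C2A methoxy group loses MeCl, the boron chelate of the C2B salicylate ionises the benzyl–oxygen bond with C6HMe5 trapping the benzyl cation (Friedel–Crafts alkylation), and the unchelated C4A methyl ether and the aryl ester, which has no alkyl–oxygen bond to break, should persist.

## Compound list

1 | 5-propylbenzene-1,3-diol (divarinol) | CCCc1cc(O)cc(O)c1 | starting material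
2 | 1,3-dimethoxy-5-propylbenzene | CCCc1cc(OC)cc(OC)c1 | intermediate
3 | (2,6-dimethoxy-4-propylphenyl)lithium | [Li]c1c(OC)cc(CCC)cc1OC | intermediate
4 | 2-chloro-1,3-dimethoxy-5-propylbenzene | CCCc1cc(OC)c(Cl)c(OC)c1 | intermediate
5 | 3-chloro-2,4-dimethoxy-6-propylbenzaldehyde | CCCc1cc(OC)c(Cl)c(OC)c1C=O | intermediate
6 | 3-chloro-2,4-dimethoxy-6-propylbenzoic acid | CCCc1cc(OC)c(Cl)c(OC)c1C(=O)O | intermediate
7 | phenyl[(trimethylsilyl)ethynyl]iodonium trifluoromethanesulfonate | C[Si](C)(C)C#C[I+]c1ccccc1.[O-]S(=O)(=O)C(F)(F)F | starting material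
8 | sodium 3-chloro-2,4-dimethoxy-6-propylbenzoate | CCCc1cc(OC)c(Cl)c(OC)c1C(=O)[O-].[Na+] | intermediate
9 | 2-[(3-chloro-2,4-dimethoxy-6-propylbenzoyl)oxy]-2-(trimethylsilyl)ethenylidene (alkylidene carbene) | [C]=C([Si](C)(C)C)OC(=O)c1c(CCC)cc(OC)c(Cl)c1OC | intermediate
10 | 2-(trimethylsilyl)ethynyl 3-chloro-2,4-dimethoxy-6-propylbenzoate | C[Si](C)(C)C#COC(=O)c1c(CCC)cc(OC)c(Cl)c1OC | intermediate
11 | dibenzyl (2R,3R)-tartrate | O[C@H]([C@@H](O)C(=O)OCc1ccccc1)C(=O)OCc1ccccc1 | starting material
12 | benzyl glyoxylate | O=CC(=O)OCc1ccccc1 | intermediate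
13 | butyltriphenylphosphonium bromide | CCCC[P+](c1ccccc1)(c1ccccc1)c1ccccc1.[Br-] | starting material
14 | butylidene(triphenyl)-λ5-phosphane | CCCC=P(c1ccccc1)(c1ccccc1)c1ccccc1 | intermediate
15 | 3-(triphenyl-λ5-phosphanylidene)hexan-2-one | CCCC(C(C)=O)=P(c1ccccc1)(c1ccccc1)c1ccccc1 | intermediate
16 | benzyl (2E)-4-oxo-3-propylpent-2-enoate | CCC/C(=C\C(=O)OCc1ccccc1)C(C)=O | intermediate
17 | lithium enolate of 16 at the methyl group (E alkene retained) | C=C(O[Li])/C(CCC)=C/C(=O)OCc1ccccc1 | intermediate
18 | benzyl (2E)-7,7,7-trifluoro-4,6-dioxo-3-propylhept-2-enoate | CCC/C(=C\C(=O)OCc1ccccc1)C(=O)CC(=O)C(F)(F)F | intermediate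
19 | benzyl (2E)-5-diazo-4-oxo-3-propylpent-2-enoate | CCC/C(=C\C(=O)OCc1ccccc1)C(=O)C=[N+]=[N-] | intermediate
20 | benzyl (2E)-5-oxo-3-propylpenta-2,4-dienoate (vinylketene) | CCC/C(=C\C(=O)OCc1ccccc1)C=C=O | intermediate
21 | benzyl (2E)-3-{2-[(3-chloro-2,4-dimethoxy-6-propylbenzoyl)oxy]-4-oxo-3-(trimethylsilyl)cyclobut-2-en-1-yl}hex-2-enoate (racemic at the ring sp3 carbon) | CCC/C(=C\C(=O)OCc1ccccc1)C1C(=O)C([Si](C)(C)C)=C1OC(=O)c1c(CCC)cc(OC)c(Cl)c1OC | intermediate
22 | benzyl (2E,4E)-5-[(3-chloro-2,4-dimethoxy-6-propylbenzoyl)oxy]-7-oxo-3-propyl-6-(trimethylsilyl)hepta-2,4,6-trienoate (dienylketene, C3B and C6B cis about C4B=C5B) | O=C=C([Si](C)(C)C)/C(OC(=O)c1c(CCC)cc(OC)c(Cl)c1OC)=C\C(CCC)=C\C(=O)OCc1ccccc1 | intermediate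
23 | benzyl 4-[(3-chloro-2,4-dimethoxy-6-propylbenzoyl)oxy]-2-oxo-6-propyl-3-(trimethylsilyl)cyclohexa-3,5-diene-1-carboxylate (racemic) | CCCC1=CC(OC(=O)c2c(CCC)cc(OC)c(Cl)c2OC)=C([Si](C)(C)C)C(=O)C1C(=O)OCc1ccccc1 | intermediate
24 | benzyl 4-[(3-chloro-2,4-dimethoxy-6-propylbenzoyl)oxy]-2-hydroxy-6-propyl-3-(trimethylsilyl)benzoate | CCCc1cc(OC(=O)c2c(CCC)cc(OC)c(Cl)c2OC)c([Si](C)(C)C)c(O)c1C(=O)OCc1ccccc1 | intermediate
25 | benzyl 4-[(3-chloro-2,4-dimethoxy-6-propylbenzoyl)oxy]-2-hydroxy-6-propylbenzoate | CCCc1cc(OC(=O)c2c(CCC)cc(OC)c(Cl)c2OC)cc(O)c1C(=O)OCc1ccccc1 | intermediate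
26 | 3-chlorodivaricatic acid | CCCc1cc(OC(=O)c2c(CCC)cc(OC)c(Cl)c2O)cc(O)c1C(=O)O | target

## Step count and risks

Total step count: 13. Longest linear sequence: 8 (steps 1–5, then 11–13).

**Step 11 (key step).**
- What may go wrong: the ynol ester may be too weak a nucleophile to intercept the vinylketene. The ketene would then be lost by dimerisation, or by light-driven E to Z isomerisation followed by closure onto its own ester carbonyl. The ynol ester may also undergo a thermal 1,3-acyl shift during the heating stage.
- Fallback (known chemistry): it sets out from 1 and 6 and comes back at 25. Divarinol 1 is carboxylated with MeOMgOCO2Me in DMF at 120 °C, then acidified, to give 2,4-dihydroxy-6-propylbenzoic acid F1. The carboxylate of F1 is alkylated with BnBr and KHCO3 in DMF to give benzyl 2,4-dihydroxy-6-propylbenzoate F2. Acid 6 and F2 are then condensed with (CF3CO)2O in toluene, the mixed-anhydride depside esterification. The hydrogen-bonded C2B hydroxyl stays free and only the C4B hydroxyl is acylated, which gives 25 directly, and the route resumes at step 13.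

**Step 5.**
- What may go wrong: the carboxylate may attack silicon instead of the β-carbon, which desilylates the iodonium salt. The moisture-sensitive ynol ester may also be hydrolysed during isolation.
- Fallback: it sets out from 6 and comes back at 10, and it reverses the polarity of the alkyne partner. Two equivalents of 6 exchange with PhI(OAc)2 in chlorobenzene, with acetic acid removed under reduced pressure, to give [bis(3-chloro-2,4-dimethoxy-6-propylbenzoyloxy)iodo]benzene F3. Lithium (trimethylsilyl)acetylide, made from trimethylsilylacetylene and n-BuLi, is added to this trivalent iodine dicarboxylate in THF at −78 °C → rt. The alkynyl(phenyl)iodonium carboxylate formed in the flask collapses to 10, and one equivalent of 6 is recovered.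

**Step 9.**
- What may go wrong: the base may remove the γ-proton of the propyl chain, which is vinylogous to the ester, and the enolate may add in Michael fashion to unreacted enone ester.
- Fallback: it sets out from 12 and comes back at 19, and it installs the diazoketone before the alkene, so no strong base meets the enone ester. Purchased triethyl 2-phosphonopentanoate F4 is hydrolysed at the carboxylic ester with NaOH in aqueous EtOH to give 2-(diethoxyphosphoryl)pentanoic acid F5. F5 is converted with (COCl)2 and catalytic DMF into 2-(diethoxyphosphoryl)pentanoyl chloride F6. F6 is acylated onto excess CH2N2 in Et2O at 0 °C (first stage of the Arndt–Eistert sequence, on a saturated acid chloride) to give diethyl (1-diazo-2-oxohexan-3-yl)phosphonate F7. Horner–Wadsworth–Emmons olefination of 12 with F7 (LiCl, DBU, MeCN, 0 °C) should give 19, with the E isomer separated by chromatography if needed. Steps 7 to 10 are bypassed.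

## Further compounds

F1 | step 11 | 2,4-dihydroxy-6-propylbenzoic acid | CCCc1cc(O)cc(O)c1C(=O)O
F2 | step 11 | benzyl 2,4-dihydroxy-6-propylbenzoate | CCCc1cc(O)cc(O)c1C(=O)OCc1ccccc1
F3 | step 5 | [bis(3-chloro-2,4-dimethoxy-6-propylbenzoyloxy)iodo]benzene | CCCc1cc(OC)c(Cl)c(OC)c1C(=O)OI(OC(=O)c1c(CCC)cc(OC)c(Cl)c1OC)c1ccccc1
F4 | step 9 | triethyl 2-phosphonopentanoate (racemic, purchased) | CCCC(C(=O)OCC)P(=O)(OCC)OCC
F5 | step 9 | 2-(diethoxyphosphoryl)pentanoic acid (racemic) | CCCC(C(=O)O)P(=O)(OCC)OCC
F6 | step 9 | 2-(diethoxyphosphoryl)pentanoyl chloride (racemic) | CCCC(C(=O)Cl)P(=O)(OCC)OCC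
F7 | step 9 | diethyl (1-diazo-2-oxohexan-3-yl)phosphonate (racemic) | CCCC(C(=O)C=[N+]=[N-])P(=O)(OCC)OCC
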